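The earlier runs and the new flask stem from a simulated flask on assumed constants, and the scatter is random.

By 10.0 min in Thursday's flask the feed has delivered E worth 91.7% of the Z charge and 24.4% of Z has reacted, so a leftover of 67.3% ought to stand ready, and I ask what that leftover is worth in rate.

common to all: Z 0.050 M
- Thursday's: E 1.1 equiv (fed, over 12 min); the very flask that is asked about, followed so far
- flask: E 1.10 equiv (fed, over 12 min); time 25 min

Thursday's run (percent of the Z charged)

| time / min | Z / % | D / % |
|---|---|---|
| 2.50 | 96.7 | 3.5 |
| 5.00 | 90.8 | 9.3 |
| 8.00 | 81.9 | 17.3 |
| 10.0 | 75.6 | 23.8 |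

(each reading ± 0.3 percentage points)

- the earlier runs do not show how much of E is bound; that part of a forecast is a guess

1. part of the Z that has reacted at 25 min
2. share of free E in free E and Q together, at 25 min

I divide the loss rate of Z by [Z] and by the leftover, and this working constant reads 0.137 min⁻¹ over the first 2.50 min but 0.0653 min⁻¹ between 8.00 min and 10.0 min, about half, so it halves every 7.26 min, a reading from points good to 0.3 percentage points. The pseudo-first-order rate of Z last reads 0.0400 min⁻¹; I hold it level until the feed stops at 12 min, then let it halve on that clock, which leaves a factor 0.289 at 25 min. Summed onto the readings, this gives 0.658 for the reaction dose, the logarithm of [Z] at the start over [Z] now, so I commit to 48.2% reacted.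

The forecast, which holds “so the reaction falls short of simple second order”, gives 59% (52% to 66%) and 55% (25% to 90%), its first figure standing above mine.

The flask gives 41.4% reacted and a free share of 15.0%.

    E ⇌ L (K = 1.80, k = 0.00200 s⁻¹)
    Z + E ⇌ G + D (K = 1.70, k = 0.0500 M⁻¹ s⁻¹)
    2 E → J (k = 0.0170 M⁻¹ s⁻¹)
    E + G ⇌ Q, settled at all times (K = 2300 M⁻¹)

By subtraction the leftover in this flask is now 68.6% of the Z charge, while free E stands at 6.42% of it. The dose actually reached is 0.534, which is 0.812 of my 0.658, so my reckoning ran high. For the neighbour flask with 4.40 equiv of E, I keep the clock and multiply 0.658 by 4.00, which gives 92.8% reacted; the computed flask gives 90.8%.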